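The numbers in the tables are simulated with made-up constants.

Repeating this run, we watch Z first: the eta and gamma runs hold it at 80.6% and 80.9% after 20.0 min, a gap smaller than the scatter of 0.5 percentage points, with X at 0.75 equiv and 1.1 equiv.

all flasks: Z 0.10 M

| flask | X | remark | time |
|---|---|---|---|
| eta | 0.75 equiv | run made earlier |  |
| gamma | 1.1 equiv | run made earlier |  |
| flask | 1.50 equiv |  | 25 min |

- eta (time / min: E / %, Z / %): 4.00: 4.0, 94.5; 8.00: 7.3, 90.9; 12.0: 9.7, 87.3; 15.0: 11.4, 85.2; 20.0: 12.2, 80.6
- gamma (time / min: E / %, Z / %): 4.00: 2.8, 94.4; 8.00: 7.0, 90.6; 12.0: 10.1, 87.8; 15.0: 11.2, 85.0; 20.0: 10.8, 80.9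

(each reading ± 0.5 percentage points)

- given per volume of solution although it is solid: X
- at the start none of X is in solution

- how much E the flask holds at 25 min, in percent of the Z charged
- how much Z the flask holds at 25 min, in percent of the Z charged

1. The order in charged X therefore reads as zero between these two charges, so we put this flask, with 1.50 equiv of X, on the same line. We keep the books on Z, its limiting reagent.
2. First entry, Z left. Between the first and last readings, the two runs lose on average 8.56 × 10⁻⁴ M/min of c_Z, which we call the drain of Z. Both runs start at 0.10 M, so they hold no second starting c_Z to compare.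
3. From the mean Z of the two runs at 20.0 min, 80.8%, the drain leaves our own figure for this flask of 76.5% at 25 min.
4. Second entry, the part of the charged Z read neither as Z nor as E. This gap grows from 2.15% to 7.75% across the same readings, and a straight line takes it to 9.50%.
5. Third entry, E, closes the books at 14.0%, our own figure.
6. The forecast gives Z 76.3% and E 10.5%. Its E stands below ours, and its grounds are that “E is evidently being consumed onward”.

The flask gives Z 77.4% and E 12.9%, with D, J and L together at 9.75%; both forecast values stand within their margins.

    Z ⇌ L + G (K = 4.63 × 10⁻⁵ M, k = 0.580 /min)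
    Q + L → E (k = 239 /M/min)
    E ⇌ D (K = 1.21, k = 0.0331 /min)
    G + E → J (k = 1.32 /M/min)
    X ⇌ Q, rate k5*(cs5 - [Q]) while solid is left; crystals form when [Q] > cs5 (solubility = 21.0 mM, k = 0.142 /min)

Raised to this X charge, the eta run holds Z at 80.9% at its last reading, against 80.9% before. The drain reckons 0.0214 M of Z lost by 25 min, and this flask lost 0.0226 M. In the neighbouring flask, at 0.060 M of Z, an unchanged drain leaves 64.3% of Z and a drain proportional to c_Z leaves 78.6%, while that flask holds 70.6%. There c_G stands at 0.0151 M, against 0.0187 M here. The Z lost in the two flasks gives an apparent order in c_Z of 0.488.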